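**Plan**
1. Numbering: naphthalene C1 (3,4-dimethoxyphenyl, ring C), C2 (OH), C3 (CHO), C7 (OH), C8 (OMe). Ring A is C1–C4 plus C4a and C8a; ring B is C4a–C8a.
2. Retrosynthesis: the C2 and C7 phenols are masked as methyl and isopropyl ethers and the C3 formyl group is traced back to a methyl ester. Ring A is then cut at C4–C4a and C1–C8a into a ring B aryne and a four-carbon aroyl dienolate (C1–C4).
3. Enabling feature: the C8 methoxy group is the neighbour of C8a. An aryne spanning C4a and C8a therefore accepts carbon at C4a and carries the new carbanion on C8a, within reach of the aroyl carbon that becomes C1. Normal aryne polarity thus sets ring C peri to the C8 methoxy group.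
4. The C1–C4 piece is cut at C2=C3 (aldol addition to methyl pyruvate, then dehydration) and at the ring C–C1 bond (aryl Grignard reagent plus a Weinreb amide).
5. Forward order: rings B and C are bought as bromoarenes, and ring A is the only ring built, closing in one flask. Ester-to-aldehyde adjustment and a double ether cleavage finish the route.
6. Stereochemistry: the target has no stereocentre. The stereocentres of the aldol and of the ring A carbinol are transient, and the alkene geometry of the dienolate precursor is erased on deprotonation.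

Key step: step 5

Assumption: ring C has no ortho substituent, so rotation about the C1–ring C bond is taken as free and the target is treated as achiral.

Step 1
Reactants: 1 4-bromo-2-methoxyphenol
Product: 2 4-bromo-2-methoxy-1-(propan-2-yloxy)benzene
Conditions: 2-bromopropane, K2CO3, DMF, 60 °C
Reagents that add atoms: 2-bromopropane, CC(C)Br
Why: In this Williamson ether synthesis the phenoxide displaces bromide from 2-bromopropane while the aryl bromide stays inert, and the isopropyl ether tolerates strong base and hydride yet can later be removed beside methyl ethers.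

Step 2
Reactants: 3 4-bromo-1,2-dimethoxybenzene; 4 N,2-dimethoxy-N-methylacetamide
Product: 6 1-(3,4-dimethoxyphenyl)-2-methoxyethan-1-one, via arylmagnesium bromide 5 (not isolated)
Conditions: Mg, THF, reflux; then 4, 0 °C → rt; 1 M HCl
Reagents that add atoms: none
Why: In this Weinreb ketone synthesis the chelated tetrahedral adduct survives until the acid quench, so the Grignard reagent adds only once, and the route avoids a Friedel–Crafts acylation with methoxyacetyl chloride, whose acylium ion readily loses CO under AlCl3.

Step 3
Reactants: 6 1-(3,4-dimethoxyphenyl)-2-methoxyethan-1-one; 7 methyl pyruvate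
Product: 9 methyl 4-(3,4-dimethoxyphenyl)-2-hydroxy-3-methoxy-2-methyl-4-oxobutanoate (racemic mixture of diastereomers), via titanium enolate 8 (not isolated)
Conditions: TiCl4, Et3N, CH2Cl2, −78 °C; then 7, −78 → −40 °C; H2O
Reagents that add atoms: none
Why: In this titanium-mediated direct crossed aldol addition, soft enolisation gives the chelated Z enolate 8, which should add to the strongly electrophilic ketone carbonyl of 7 faster than 7 is enolised, and the two new stereocentres are left uncontrolled because step 4 erases both.

Step 4
Reactants: 9 methyl 4-(3,4-dimethoxyphenyl)-2-hydroxy-3-methoxy-2-methyl-4-oxobutanoate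
Product: 11 methyl (E)-4-(3,4-dimethoxyphenyl)-3-methoxy-2-methyl-4-oxobut-2-enoate, via tertiary mesylate 10 (not isolated)
Conditions: MsCl, Et3N, CH2Cl2, 0 °C; then DBU, 0 °C → rt
Reagents that add atoms: none
Why: Mesylation by way of sulfene reaches the tertiary hydroxyl group, the acidic C–H next to the aryl ketone then allows an E1cB elimination, and DBU draws any exo-methylene isomer into the push-pull conjugated alkene, whose geometry (E expected, as for β-alkoxyacrylates) does not matter because step 5 erases it.

Step 5
Reactants: 11 methyl (E)-4-(3,4-dimethoxyphenyl)-3-methoxy-2-methyl-4-oxobut-2-enoate; 2 4-bromo-2-methoxy-1-(propan-2-yloxy)benzene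
Product: 15 methyl 4-(3,4-dimethoxyphenyl)-3,5-dimethoxy-6-(propan-2-yloxy)naphthalene-2-carboxylate, via lithium dienolate 12 (not isolated), via dialkoxybenzyne 13 (not isolated), via dihydronaphthalenol 14 (not isolated)
Conditions: lithium 2,2,6,6-tetramethylpiperidide (LiTMP, 4 equiv, from 2,2,6,6-tetramethylpiperidine and n-BuLi), THF, −78 °C, add 11; then 2 (2 equiv) slowly, −78 °C → rt; 1 M HCl; crude product, TsOH·H2O (cat.), CH2Cl2, rt
Reagents that add atoms: none
Why: LiTMP, which can neither add to a carbonyl group nor deliver hydride, removes a proton from the C-methyl group of 11 (the only acidic C–H, vinylogous to the aryl ketone) to give the cross-conjugated dienolate 12, and it metalates 2 at the one C–H flanked by bromine and methoxy, so that loss of LiBr gives aryne 13. The CH2 terminus of 12 bonds to C4a through the s-cis dienolate (stepwise or as an asynchronous (4+2) cycloaddition), which restores the enone with C1 and C4 cis on C2=C3, and the C8a carbanion closes ring A by 6-exo-trig addition to the ketone carbon C1. Acid then ionises the tertiary, doubly benzylic carbinol 14 and loss of a C4 proton aromatises ring A, so the single stereocentre of 14 (C1), formed racemic, disappears. The closest known reaction type is the anionic annulation of lithium dienolates of unsaturated esters and ketones with base-generated arynes, which gives 1-naphthols or, from ketones after dehydration, 1-substituted naphthalenes. Three selectivities are needed: aryne regiochemistry comes from the inductive pull of the C8 methoxy group, which places the developing carbanion on C8a and the nucleophile on C4a; γ over α attack comes from the fully substituted, methoxy-bearing α-carbon C2; and closure on the ketone comes from the ester being the weaker electrophile, able to give only a strained five-membered ring. Adding 11 to excess base before any aryne is present keeps neutral 11 away from its own dienolate.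

Step 6
Reactants: 15 methyl 4-(3,4-dimethoxyphenyl)-3,5-dimethoxy-6-(propan-2-yloxy)naphthalene-2-carboxylate
Product: 16 [4-(3,4-dimethoxyphenyl)-3,5-dimethoxy-6-(propan-2-yloxy)naphthalen-2-yl]methanol
Conditions: diisobutylaluminium hydride (2.5 equiv), CH2Cl2, −78 → 0 °C; aq. potassium sodium tartrate
Reagents that add atoms: none
Why: Hydride reduction of an aromatic ester with two or more equivalents of the aluminium hydride goes cleanly to the benzylic alcohol, and the aryl ethers are inert.

Step 7
Reactants: 16 [4-(3,4-dimethoxyphenyl)-3,5-dimethoxy-6-(propan-2-yloxy)naphthalen-2-yl]methanol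
Product: 17 4-(3,4-dimethoxyphenyl)-3,5-dimethoxy-6-(propan-2-yloxy)naphthalene-2-carbaldehyde
Conditions: MnO2 (excess), CH2Cl2, rt
Reagents that add atoms: none
Why: MnO2 oxidation is selective for benzylic alcohols and stops at the aldehyde.

Step 8
Reactants: 17 4-(3,4-dimethoxyphenyl)-3,5-dimethoxy-6-(propan-2-yloxy)naphthalene-2-carbaldehyde
Product: 18 vitrofolal B, 4-(3,4-dimethoxyphenyl)-3,6-dihydroxy-5-methoxynaphthalene-2-carbaldehyde
Conditions: BCl3 (excess), CH2Cl2, −78 → 0 °C; then H2O
Reagents that add atoms: none
Why: In this Lewis acid ether cleavage, BCl3 held between the formyl oxygen and the C2 ether oxygen in a six-membered chelate lets chloride remove that methyl group, the isopropyl ether goes by easy loss of a secondary alkyl group, and unchelated aryl methyl ethers are known to resist BCl3 at or below 0 °C.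

**Compound list**
1 | 4-bromo-2-methoxyphenol | COc1cc(Br)ccc1O | starting material
2 | 4-bromo-2-methoxy-1-(propan-2-yloxy)benzene | COc1cc(Br)ccc1OC(C)C | intermediate
3 | 4-bromo-1,2-dimethoxybenzene | COc1ccc(Br)cc1OC | starting material
4 | N,2-dimethoxy-N-methylacetamide | COCC(=O)N(C)OC | starting material
5 | (3,4-dimethoxyphenyl)magnesium bromide | COc1ccc([Mg]Br)cc1OC | intermediate
6 | 1-(3,4-dimethoxyphenyl)-2-methoxyethan-1-one | COCC(=O)c1ccc(OC)c(OC)c1 | intermediate
7 | methyl pyruvate (methyl 2-oxopropanoate) | COC(=O)C(C)=O | starting material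
8 | trichloro{[(Z)-1-(3,4-dimethoxyphenyl)-2-methoxyethenyl]oxy}titanium | CO/C=C(\O[Ti](Cl)(Cl)Cl)c1ccc(OC)c(OC)c1 | intermediate
9 | methyl 4-(3,4-dimethoxyphenyl)-2-hydroxy-3-methoxy-2-methyl-4-oxobutanoate (racemic, both diastereomers) | COC(=O)C(C)(O)C(OC)C(=O)c1ccc(OC)c(OC)c1 | intermediate
10 | methyl 4-(3,4-dimethoxyphenyl)-3-methoxy-2-methyl-2-(methanesulfonyloxy)-4-oxobutanoate (racemic, both diastereomers) | COC(=O)C(C)(OS(C)(=O)=O)C(OC)C(=O)c1ccc(OC)c(OC)c1 | intermediate
11 | methyl (E)-4-(3,4-dimethoxyphenyl)-3-methoxy-2-methyl-4-oxobut-2-enoate | COC(=O)/C(C)=C(/OC)C(=O)c1ccc(OC)c(OC)c1 | intermediate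
12 | lithium 1-(3,4-dimethoxyphenyl)-2-methoxy-3-(methoxycarbonyl)buta-1,3-dien-1-olate (enolate geometry not fixed and lost on C–C bond formation) | [Li+].[O-]C(=C(OC)C(=C)C(=O)OC)c1ccc(OC)c(OC)c1 | intermediate
13 | 1,2-didehydro-3-methoxy-4-(propan-2-yloxy)benzene | COC1=C(OC(C)C)C=CC#C1 | intermediate
14 | methyl 4-(3,4-dimethoxyphenyl)-4-hydroxy-3,5-dimethoxy-6-(propan-2-yloxy)-1,4-dihydronaphthalene-2-carboxylate (racemic) | COC(=O)C1=C(OC)C(O)(c2ccc(OC)c(OC)c2)c2c(C1)ccc(OC(C)C)c2OC | intermediate
15 | methyl 4-(3,4-dimethoxyphenyl)-3,5-dimethoxy-6-(propan-2-yloxy)naphthalene-2-carboxylate | COC(=O)c1cc2ccc(OC(C)C)c(OC)c2c(-c2ccc(OC)c(OC)c2)c1OC | intermediate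
16 | [4-(3,4-dimethoxyphenyl)-3,5-dimethoxy-6-(propan-2-yloxy)naphthalen-2-yl]methanol | OCc1cc2ccc(OC(C)C)c(OC)c2c(-c2ccc(OC)c(OC)c2)c1OC | intermediate
17 | 4-(3,4-dimethoxyphenyl)-3,5-dimethoxy-6-(propan-2-yloxy)naphthalene-2-carbaldehyde | O=Cc1cc2ccc(OC(C)C)c(OC)c2c(-c2ccc(OC)c(OC)c2)c1OC | intermediate
18 | vitrofolal B, 4-(3,4-dimethoxyphenyl)-3,6-dihydroxy-5-methoxynaphthalene-2-carbaldehyde | COc1ccc(-c2c(O)c(C=O)cc3ccc(O)c(OC)c23)cc1OC | target

Total step count: 8. Longest linear sequence: 7 steps (steps 2 to 8, from 3); step 1 is the side branch.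

**Steps most likely to fail**

**Step 5.** The dienolate may be arylated at its α-carbon or through an s-trans conformer. In either case the C8a carbanion cannot reach the ketone and is merely protonated. The dienolate may also condense with itself, and the amine may capture the aryne.

The fallback sets out from 2 and comes back at 16. Ring C is left out of the annulation and attached afterwards by cross-coupling, so the aryne meets an ester dienolate, the best-documented partner for this annulation.
- Commercial diethyl 2-methyl-3-oxobutanedioate is O-methylated (Me2SO4, K2CO3, acetone) to diethyl (Z)-2-methoxy-3-methylbut-2-enedioate F1.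
- F1 and 2 are treated with LiTMP as in step 5, and aryne 13 forms the same C4–C4a and C1–C8a bonds. The C8a carbanion now closes on an ester carbon, ethoxide leaves, and tautomerisation should give ethyl 4-hydroxy-3,5-dimethoxy-6-(propan-2-yloxy)naphthalene-2-carboxylate F2.
- Tf2O and pyridine convert it into ethyl 3,5-dimethoxy-6-(propan-2-yloxy)-4-(trifluoromethanesulfonyloxy)naphthalene-2-carboxylate F3.
- Suzuki–Miyaura coupling with (3,4-dimethoxyphenyl)boronic acid (Pd(OAc)2, SPhos, K3PO4, toluene/water, 100 °C) gives ethyl 4-(3,4-dimethoxyphenyl)-3,5-dimethoxy-6-(propan-2-yloxy)naphthalene-2-carboxylate F4.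
- Diisobutylaluminium hydride reduces F4 to 16.

**Step 4.** The crowded, electron-poor tertiary hydroxyl group may resist sulfonylation, and the free aldol may undergo retro-aldol cleavage under the basic conditions.

The fallback sets out from 6 and comes back at 11. The C2–C3 bond is made by alkylation and the alkene by dehydrogenation, so no aldol is involved.
- 6 is alkylated with methyl 2-bromopropanoate (LiN(SiMe3)2, THF, −78 °C) to methyl 4-(3,4-dimethoxyphenyl)-3-methoxy-2-methyl-4-oxobutanoate F5 (mixture of diastereomers).
- Renewed deprotonation at the more acidic position next to the ketone, followed by PhSeBr, gives methyl 4-(3,4-dimethoxyphenyl)-3-methoxy-2-methyl-4-oxo-3-(phenylselanyl)butanoate F6.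
- H2O2 oxidises it to methyl 4-(3,4-dimethoxyphenyl)-3-methoxy-2-methyl-4-oxo-3-(phenylseleninyl)butanoate F7.
- F7 undergoes syn elimination towards its only β-hydrogen and delivers 11.

**Step 8.** A third methyl group may be lost while the crowded C2 ether is still being cleaved. The candidates are the C8 ether, through a five-membered chelate to boron held on the freed C7 oxygen, and the ring C ethers.

The fallback sets out from 17 and comes back at 18. The two cleavages are separated, and the methyl ether is removed by nucleophilic rather than Lewis acid chemistry.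
- Heating 17 with LiCl in DMF lets chloride attack only the methyl group whose departing phenoxide is stabilised by the ortho formyl group. This gives 4-(3,4-dimethoxyphenyl)-3-hydroxy-5-methoxy-6-(propan-2-yloxy)naphthalene-2-carbaldehyde F8.
- The isopropyl ether is then cleaved on its own with AlCl3 in CH2Cl2 at or below room temperature, conditions known to spare aryl methyl ethers, to give 18.

**Further compounds**
F1 | step 5 | diethyl (Z)-2-methoxy-3-methylbut-2-enedioate | CCOC(=O)/C(OC)=C(\C)C(=O)OCC
F2 | step 5 | ethyl 4-hydroxy-3,5-dimethoxy-6-(propan-2-yloxy)naphthalene-2-carboxylate | CCOC(=O)c1cc2ccc(OC(C)C)c(OC)c2c(O)c1OC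
F3 | step 5 | ethyl 3,5-dimethoxy-6-(propan-2-yloxy)-4-(trifluoromethanesulfonyloxy)naphthalene-2-carboxylate | CCOC(=O)c1cc2ccc(OC(C)C)c(OC)c2c(OS(=O)(=O)C(F)(F)F)c1OC
F4 | step 5 | ethyl 4-(3,4-dimethoxyphenyl)-3,5-dimethoxy-6-(propan-2-yloxy)naphthalene-2-carboxylate | CCOC(=O)c1cc2ccc(OC(C)C)c(OC)c2c(-c2ccc(OC)c(OC)c2)c1OC
F5 | step 4 | methyl 4-(3,4-dimethoxyphenyl)-3-methoxy-2-methyl-4-oxobutanoate (mixture of diastereomers) | COC(=O)C(C)C(OC)C(=O)c1ccc(OC)c(OC)c1
F6 | step 4 | methyl 4-(3,4-dimethoxyphenyl)-3-methoxy-2-methyl-4-oxo-3-(phenylselanyl)butanoate (mixture of diastereomers) | COC(=O)C(C)C(OC)([Se]c1ccccc1)C(=O)c1ccc(OC)c(OC)c1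
F7 | step 4 | methyl 4-(3,4-dimethoxyphenyl)-3-methoxy-2-methyl-4-oxo-3-(phenylseleninyl)butanoate (mixture of diastereomers) | COC(=O)C(C)C(OC)([Se](=O)c1ccccc1)C(=O)c1ccc(OC)c(OC)c1
F8 | step 8 | 4-(3,4-dimethoxyphenyl)-3-hydroxy-5-methoxy-6-(propan-2-yloxy)naphthalene-2-carbaldehyde | O=Cc1cc2ccc(OC(C)C)c(OC)c2c(-c2ccc(OC)c(OC)c2)c1O
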